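**Plan**

1. Numbering: lactone O1, C2(=O), C3, C4, C5; C7' is the carbinol carbon on C3; ring A is the aryl of the C4 benzyl group, ring B the aryl on C7'. The C2(=O)–C3–C7'(OH) unit is a syn β-hydroxy carbonyl array, which is the opened form of a cis-3,4-disubstituted oxetan-2-one whose ring oxygen is the C7' oxygen acylated by C2.
2. Cuts: the two phenol protecting groups come off first; the O1–C2 bond of the five-membered lactone is then exchanged for a C2–O(C7') bond (γ-lactone back to β-lactone, C5 becoming a vinyl carbon); the oxetanone is cut at C3–C7' and C2–O into the ketene of acid chloride 10 and aldehyde 12.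
3. Acid chloride 10 is cut at C3–C4 (malonate plus a branched allyl unit, iridium-catalysed allylic alkylation) and at the alkene of the allylic carbonate (cross-metathesis of O-benzyleugenol).
4. Forward: the C2–C5 chain carrying ring A is built in steps 1–7, ring B arrives with the aldehyde, the four-membered lactone closes in step 9 and is traded for the five-membered lactone in step 10, and one hydrogenolysis finishes the route.
5. Stereochemistry: C4 comes from the chiral phosphoramidite in the iridium step; C3 and C7' come from the cinchona alkaloid catalyst and the closed transition state of the cycloaddition (cis lactone = syn aldol); the ring expansion is an acyl transfer that touches no stereocentre.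

Key step: step 9

Assumption: the absolute sense of the two chiral catalysts is assigned by analogy with related additions — the (Ra,Rc,Rc) phosphoramidite for the (S)-malonate 7 and O-trimethylsilylquinidine for the (3S,4S) β-lactone 14 — and each has an equally available mirror-image or pseudo-enantiomeric partner (the (Sa,Sc,Sc) ligand, O-trimethylsilylquinine) should the opposite sense be found.

**Route**

Step 1
Reactants: 1 eugenol (4-allyl-2-methoxyphenol)
Product: 2 4-allyl-1-(benzyloxy)-2-methoxybenzene (O-benzyleugenol)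
Conditions: BnBr, K2CO3, acetone, reflux
Reagents that add atoms: benzyl bromide, BrCc1ccccc1
Why: Williamson ether synthesis (SN2 of the phenoxide on benzyl bromide) should mask the ring A phenol as an ether that survives every step up to the final hydrogenolysis.

Step 2
Reactants: 3 (Z)-but-2-ene-1,4-diol
Product: 4 (Z)-but-2-ene-1,4-diyl dimethyl bis(carbonate)
Conditions: ClCO2Me, pyridine, CH2Cl2, 0 °C → rt
Reagents that add atoms: methyl chloroformate, COC(=O)Cl
Why: O-acylation of both primary alcohols with a chloroformate should give the symmetrical bis(carbonate), which supplies the leaving group needed for the iridium step.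

Step 3
Reactants: 2 O-benzyleugenol; 4 (Z)-but-2-ene-1,4-diyl dimethyl bis(carbonate)
Product: 5 (E)-4-[4-(benzyloxy)-3-methoxyphenyl]but-2-en-1-yl methyl carbonate
Conditions: second-generation Grubbs catalyst (H2IMes)(PCy3)Cl2Ru=CHPh (3 mol%), 4 (3 equiv), 1,4-benzoquinone (10 mol%), CH2Cl2, 40 °C
Reagents that add atoms: none
Why: Olefin cross-metathesis of a terminal allylarene with an excess of a symmetrical cis-but-2-ene-1,4-diyl partner is a standard route to the (E)-allylic carbonate, and benzoquinone should suppress ruthenium hydride migration of the allyl double bond into conjugation with ring A.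

Step 4
Reactants: 5 (E)-4-[4-(benzyloxy)-3-methoxyphenyl]but-2-en-1-yl methyl carbonate; 6 dimethyl malonate
Product: 7 dimethyl 2-{(2S)-1-[4-(benzyloxy)-3-methoxyphenyl]but-3-en-2-yl}propanedioate
Conditions: 6, NaH, THF, 0 °C; then 5, [Ir(cod)Cl]2 (2 mol%), (Ra)-1,1'-binaphthyl-2,2'-diyl N,N-bis[(R)-1-phenylethyl]phosphoramidite (4 mol%), 1,5,7-triazabicyclo[4.4.0]dec-5-ene (8 mol%), THF, rt
Reagents that add atoms: none
Why: Iridium-catalysed asymmetric allylic alkylation, in which the cyclometalated iridium phosphoramidite complex ionises the linear carbonate and sodium dimethyl malonate attacks the substituted allyl terminus, should give the branched product with the future C4 set by the ligand.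

Step 5
Reactants: 7 dimethyl 2-{(2S)-1-[4-(benzyloxy)-3-methoxyphenyl]but-3-en-2-yl}propanedioate
Product: 8 methyl (3R)-3-{[4-(benzyloxy)-3-methoxyphenyl]methyl}pent-4-enoate
Conditions: NaCl, H2O, DMSO, 150 °C
Reagents that add atoms: none
Why: Krapcho dealkoxycarbonylation (chloride demethylates one ester and the carboxylate loses CO2) should remove one ester without touching the stereocentre, which is β to the remaining ester and cannot enolise.

Step 6
Reactants: 8 methyl (3R)-3-{[4-(benzyloxy)-3-methoxyphenyl]methyl}pent-4-enoate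
Product: 9 (3R)-3-{[4-(benzyloxy)-3-methoxyphenyl]methyl}pent-4-enoic acid
Conditions: LiOH, THF–MeOH–H2O, rt; then 1 M HCl
Reagents that add atoms: lithium hydroxide, [Li+].[OH-]
Why: Ester saponification under mild aqueous base should give the acid with the benzyl ether, the alkene and the β-stereocentre unaffected.

Step 7
Reactants: 9 (3R)-3-{[4-(benzyloxy)-3-methoxyphenyl]methyl}pent-4-enoic acid
Product: 10 (3R)-3-{[4-(benzyloxy)-3-methoxyphenyl]methyl}pent-4-enoyl chloride
Conditions: (COCl)2, DMF (cat.), CH2Cl2, 0 °C → rt; used crude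
Reagents that add atoms: oxalyl chloride, O=C(Cl)C(Cl)=O
Why: Acid chloride formation through the Vilsmeier-type chloroiminium species runs under neutral conditions with only gaseous by-products, so the crude chloride can be taken straight into the cycloaddition.

Step 8
Reactants: 11 vanillin (4-hydroxy-3-methoxybenzaldehyde)
Product: 12 benzyl 4-formyl-2-methoxyphenyl carbonate
Conditions: CbzCl, Et3N, CH2Cl2, 0 °C
Reagents that add atoms: benzyl chloroformate, O=C(Cl)OCc1ccccc1
Why: O-acylation of the phenol with a chloroformate should give an aryl carbonate that is electron-withdrawing (keeping the aldehyde electrophilic and the later benzylic C–O bond reluctant to ionise) and that is removed by the same hydrogenolysis as the benzyl ether.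

Step 9
Reactants: 10 (3R)-3-{[4-(benzyloxy)-3-methoxyphenyl]methyl}pent-4-enoyl chloride; 12 benzyl 4-formyl-2-methoxyphenyl carbonate
Product: 14 (3S,4S)-3-{(2S)-1-[4-(benzyloxy)-3-methoxyphenyl]but-3-en-2-yl}-4-{4-[(benzyloxycarbonyl)oxy]-3-methoxyphenyl}oxetan-2-one (cis β-lactone), via ketene 13 (not isolated)
Conditions: O-trimethylsilylquinidine (15 mol%), LiClO4 (2 equiv), iPr2NEt (2.5 equiv), CH2Cl2–Et2O, −78 → −40 °C, slow addition of 10
Reagents that add atoms: none
Why: iPr2NEt dehydrochlorinates 10 to ketene 13, the quinuclidine nitrogen of the alkaloid adds to the ketene carbonyl carbon on the side away from the C4 substituent to give a (Z)-acylammonium enolate, this enolate adds through a lithium-bridged chair-like six-membered transition state to aldehyde 12 held on Li+, and the lithium aldolate oxygen then attacks the acylammonium carbon and expels the alkaloid. The closest known reaction is the cinchona alkaloid/lithium salt-catalysed acyl halide–aldehyde cyclocondensation, a formal ketene–aldehyde [2+2] that gives cis-3,4-disubstituted oxetan-2-ones from alkyl-substituted ketenes. The oxetan-2-one closes by 4-exo-trig attack of the C7' oxygen on C2, the C3–C7' bond having been made in the preceding aldol event. C3 is set by the alkaloid, which screens one face of the enolate (catalyst control), C7' is set relative to C3 by the closed transition state of the (Z)-enolate, which places the aryl group cis to the C3 substituent, and C4 is carried in unchanged from 10. The step needs catalyst control to override the resident C4 centre and cross-addition to win over ketene dimerisation: C4 carries no coordinating group and lies outside the bond-forming array, the aldehyde cannot enolise and is kept electrophilic by the carbonate on ring B, and slow addition of 10 keeps the ketene concentration low. The same carbonate should make the benzylic C7'–O bond of the 4-aryl β-lactone reluctant to ionise, so that loss of CO2 to a styrene should not compete at or below room temperature.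

Step 10
Reactants: 14 (3S,4S)-3-{(2S)-1-[4-(benzyloxy)-3-methoxyphenyl]but-3-en-2-yl}-4-{4-[(benzyloxycarbonyl)oxy]-3-methoxyphenyl}oxetan-2-one
Product: 17 benzyl 4-[(S)-{(3S,4R)-4-[4-(benzyloxy)-3-methoxybenzyl]-2-oxooxolan-3-yl}(hydroxy)methyl]-2-methoxyphenyl carbonate, via aldehyde 15 (not isolated), via hydroxy-β-lactone 16 (not isolated)
Conditions: O3, CH2Cl2–MeOH, −78 °C (Sudan red 7B end point); then NaBH4, −78 → 0 °C; aq NH4Cl
Reagents that add atoms: ozone, [O-][O+]=O
Why: Criegee ozonolysis cleaves the only alkene (the indicator dye guards ring A and the benzyl groups against excess ozone), borohydride reduces the ozonide through aldehyde 15 to the primary alcohol before C4 can epimerise, and the C5 alkoxide of 16 then attacks the strained acyl carbon C2 (5-exo-trig translactonisation with acyl–oxygen cleavage), so the five-membered lactone should form and the C7' oxygen be released with its configuration intact.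

Step 11
Reactants: 17 benzyl 4-[(S)-{(3S,4R)-4-[4-(benzyloxy)-3-methoxybenzyl]-2-oxooxolan-3-yl}(hydroxy)methyl]-2-methoxyphenyl carbonate
Product: 18 (3S,4R)-3-[(S)-hydroxy(4-hydroxy-3-methoxyphenyl)methyl]-4-(4-hydroxy-3-methoxybenzyl)oxolan-2-one (target)
Conditions: H2 (1 atm), Pd/C (palladium on carbon), EtOAc, rt
Reagents that add atoms: none
Why: Heterogeneous catalytic hydrogenolysis should remove the benzyl ether of ring A and the benzyl carbonate of ring B (the carbonic acid monoester loses CO2) under neutral conditions that spare the lactone, the three stereocentres and, if the reaction is stopped at full debenzylation, the benzylic C7' alcohol.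

**Compound list**

1 | eugenol (4-allyl-2-methoxyphenol) | COc1cc(CC=C)ccc1O | starting material
2 | 4-allyl-1-(benzyloxy)-2-methoxybenzene | C=CCc1ccc(OCc2ccccc2)c(OC)c1 | intermediate
3 | (Z)-but-2-ene-1,4-diol | OC/C=C\CO | starting material
4 | (Z)-but-2-ene-1,4-diyl dimethyl bis(carbonate) | COC(=O)OC/C=C\COC(=O)OC | intermediate
5 | (E)-4-[4-(benzyloxy)-3-methoxyphenyl]but-2-en-1-yl methyl carbonate | COC(=O)OC/C=C/Cc1ccc(OCc2ccccc2)c(OC)c1 | intermediate
6 | dimethyl malonate | COC(=O)CC(=O)OC | starting material
7 | dimethyl 2-{(2S)-1-[4-(benzyloxy)-3-methoxyphenyl]but-3-en-2-yl}propanedioate | COC(=O)C(C(=O)OC)[C@@H](Cc1ccc(OCc2ccccc2)c(OC)c1)C=C | intermediate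
8 | methyl (3R)-3-{[4-(benzyloxy)-3-methoxyphenyl]methyl}pent-4-enoate | COC(=O)C[C@@H](Cc1ccc(OCc2ccccc2)c(OC)c1)C=C | intermediate
9 | (3R)-3-{[4-(benzyloxy)-3-methoxyphenyl]methyl}pent-4-enoic acid | OC(=O)C[C@@H](Cc1ccc(OCc2ccccc2)c(OC)c1)C=C | intermediate
10 | (3R)-3-{[4-(benzyloxy)-3-methoxyphenyl]methyl}pent-4-enoyl chloride | O=C(Cl)C[C@@H](Cc1ccc(OCc2ccccc2)c(OC)c1)C=C | intermediate
11 | vanillin (4-hydroxy-3-methoxybenzaldehyde) | COc1cc(C=O)ccc1O | starting material
12 | benzyl 4-formyl-2-methoxyphenyl carbonate | O=Cc1ccc(OC(=O)OCc2ccccc2)c(OC)c1 | intermediate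
13 | (3S)-3-{[4-(benzyloxy)-3-methoxyphenyl]methyl}penta-1,4-dien-1-one (ketene) | O=C=C[C@@H](Cc1ccc(OCc2ccccc2)c(OC)c1)C=C | intermediate
14 | (3S,4S)-3-{(2S)-1-[4-(benzyloxy)-3-methoxyphenyl]but-3-en-2-yl}-4-{4-[(benzyloxycarbonyl)oxy]-3-methoxyphenyl}oxetan-2-one | O=C1O[C@H](c2ccc(OC(=O)OCc3ccccc3)c(OC)c2)[C@@H]1[C@@H](Cc1ccc(OCc2ccccc2)c(OC)c1)C=C | intermediate
15 | (2R)-3-[4-(benzyloxy)-3-methoxyphenyl]-2-[(2S,3S)-2-{4-[(benzyloxycarbonyl)oxy]-3-methoxyphenyl}-4-oxooxetan-3-yl]propanal | O=C1O[C@H](c2ccc(OC(=O)OCc3ccccc3)c(OC)c2)[C@@H]1[C@@H](Cc1ccc(OCc2ccccc2)c(OC)c1)C=O | intermediate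
16 | (3S,4S)-3-{(2R)-1-[4-(benzyloxy)-3-methoxyphenyl]-3-hydroxypropan-2-yl}-4-{4-[(benzyloxycarbonyl)oxy]-3-methoxyphenyl}oxetan-2-one | O=C1O[C@H](c2ccc(OC(=O)OCc3ccccc3)c(OC)c2)[C@@H]1[C@@H](Cc1ccc(OCc2ccccc2)c(OC)c1)CO | intermediate
17 | benzyl 4-[(S)-{(3S,4R)-4-[4-(benzyloxy)-3-methoxybenzyl]-2-oxooxolan-3-yl}(hydroxy)methyl]-2-methoxyphenyl carbonate | COc1cc(C[C@H]2COC(=O)[C@@H]2[C@H](O)c2ccc(OC(=O)OCc3ccccc3)c(OC)c2)ccc1OCc1ccccc1 | intermediate
18 | (3S,4R)-3-[(S)-hydroxy(4-hydroxy-3-methoxyphenyl)methyl]-4-(4-hydroxy-3-methoxybenzyl)oxolan-2-one | COc1cc(C[C@H]2COC(=O)[C@@H]2[C@H](O)c2ccc(O)c(OC)c2)ccc1O | target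

**Totals and risks**

Total step count: 11. Longest linear sequence: 9 steps (steps 1, 3, 4, 5, 6, 7, 9, 10, 11, from eugenol).

Steps most likely to fail:

Step 9. The alkaloid and the resident C4 centre may be mismatched, so that facial selectivity at the enolate is poor. Addition to the aromatic aldehyde may also be slow enough for ketene dimerisation to take over, and the 4-aryl β-lactone may lose CO2 on handling. The fallback replaces the catalytic cycloaddition by an auxiliary-controlled aldol and sets out from 10. Acylation of lithiated (4S)-4-benzyl-1,3-oxazolidin-2-one (n-BuLi, THF, −78 °C) with 10 should give the N-acyl oxazolidinone F1. An Evans boron syn-aldol reaction (Bu2BOTf, iPr2NEt, CH2Cl2, −78 → 0 °C, then 12) should give the syn-aldol adduct F2 with the same C3 and C7' configurations, by way of the (Z)-boron enolate and a Zimmerman–Traxler transition state. Ozonolysis and borohydride reduction as in step 10 then pass through the aldehyde imide F3 and the γ-hydroxy imide F4. The C5 alkoxide of F4 displaces the oxazolidinone, and the fallback returns to the route at 17.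

Step 10. Ozone may attack the electron-rich ring A or the benzylic ether C–H bonds before the terminal alkene is consumed, and the intermediate aldehyde may epimerise at C4. The fallback sets out from 14 and swaps ozone for an osmium-based cleavage (Lemieux–Johnson oxidation: OsO4 (cat.), NaIO4, 2,6-lutidine, dioxane–H2O, rt). The vicinal diol F5 is formed and cleaved by periodate in the same flask, before its secondary hydroxyl can open the β-lactone. This returns to the route at aldehyde 15, which is reduced with NaBH4 in THF–MeOH at −40 °C and passes through 16 to 17.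

Step 11. Hydrogenolysis may not stop at the protecting groups: once ring B is a free, electron-rich phenol, the benzylic C7'–O bond can also be reduced. The fallback sets out from 17 and covers the carbinol before hydrogenation. Silylation (TBSOTf, 2,6-lutidine, CH2Cl2, −78 → 0 °C) should give the C7' silyl ether F6. Hydrogenolysis (H2, Pd/C, EtOAc) should then give the bisphenol silyl ether F7, whose hindered benzylic silyl ether resists C–O reduction. Desilylation with HF·pyridine in THF at 0 °C under non-basic conditions returns to the route at 18.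

Further compounds
F1 | step 9 | (4S)-4-benzyl-3-[(3R)-3-{[4-(benzyloxy)-3-methoxyphenyl]methyl}pent-4-enoyl]-1,3-oxazolidin-2-one | O=C1OC[C@H](Cc2ccccc2)N1C(=O)C[C@@H](Cc1ccc(OCc2ccccc2)c(OC)c1)C=C
F2 | step 9 | (4S)-4-benzyl-3-[(2S,3S)-3-{[4-(benzyloxy)-3-methoxyphenyl]methyl}-2-[(S)-{4-[(benzyloxycarbonyl)oxy]-3-methoxyphenyl}(hydroxy)methyl]pent-4-enoyl]-1,3-oxazolidin-2-one | O=C1OC[C@H](Cc2ccccc2)N1C(=O)[C@H]([C@H](O)c1ccc(OC(=O)OCc2ccccc2)c(OC)c1)[C@@H](Cc1ccc(OCc2ccccc2)c(OC)c1)C=C
F3 | step 9 | (4S)-4-benzyl-3-[(2S,3R)-3-{[4-(benzyloxy)-3-methoxyphenyl]methyl}-2-[(S)-{4-[(benzyloxycarbonyl)oxy]-3-methoxyphenyl}(hydroxy)methyl]-4-oxobutanoyl]-1,3-oxazolidin-2-one | O=C1OC[C@H](Cc2ccccc2)N1C(=O)[C@H]([C@H](O)c1ccc(OC(=O)OCc2ccccc2)c(OC)c1)[C@@H](Cc1ccc(OCc2ccccc2)c(OC)c1)C=O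
F4 | step 9 | (4S)-4-benzyl-3-[(2S,3R)-3-{[4-(benzyloxy)-3-methoxyphenyl]methyl}-4-hydroxy-2-[(S)-{4-[(benzyloxycarbonyl)oxy]-3-methoxyphenyl}(hydroxy)methyl]butanoyl]-1,3-oxazolidin-2-one | O=C1OC[C@H](Cc2ccccc2)N1C(=O)[C@H]([C@H](O)c1ccc(OC(=O)OCc2ccccc2)c(OC)c1)[C@@H](Cc1ccc(OCc2ccccc2)c(OC)c1)CO
F5 | step 10 | (3S,4S)-3-{(2R)-1-[4-(benzyloxy)-3-methoxyphenyl]-3,4-dihydroxybutan-2-yl}-4-{4-[(benzyloxycarbonyl)oxy]-3-methoxyphenyl}oxetan-2-one (both epimers at the new carbinol) | O=C1O[C@H](c2ccc(OC(=O)OCc3ccccc3)c(OC)c2)[C@@H]1[C@@H](Cc1ccc(OCc2ccccc2)c(OC)c1)C(O)CO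
F6 | step 11 | benzyl 4-[(S)-{(3S,4R)-4-[4-(benzyloxy)-3-methoxybenzyl]-2-oxooxolan-3-yl}{[tert-butyl(dimethyl)silyl]oxy}methyl]-2-methoxyphenyl carbonate | COc1cc(C[C@H]2COC(=O)[C@@H]2[C@H](O[Si](C)(C)C(C)(C)C)c2ccc(OC(=O)OCc3ccccc3)c(OC)c2)ccc1OCc1ccccc1
F7 | step 11 | (3S,4R)-3-[(S)-{[tert-butyl(dimethyl)silyl]oxy}(4-hydroxy-3-methoxyphenyl)methyl]-4-(4-hydroxy-3-methoxybenzyl)oxolan-2-one | COc1cc(C[C@H]2COC(=O)[C@@H]2[C@H](O[Si](C)(C)C(C)(C)C)c2ccc(O)c(OC)c2)ccc1O
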